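What is left of the incoming ligand is the quantity to follow in the grey flask. Each exchange burns one incoming ligand, so the charge sets an exchange budget of 50.0%, the incoming ligand charged as a fraction of the starting complex charged.

| flask | starting complex | incoming ligand | scavenger | remark | time |
|---|---|---|---|---|---|
| grey | 0.25 M | 0.125 M | 0.25 M | the very flask that is asked about, followed so far |  |
| ochre | 0.25 M | 0.125 M | 0.50 M | run made earlier |  |
| flask | 0.25 M | 0.125 M | 0.250 M |  | 5.0 h |

| run | time / min | complex with one exchanged / % | starting complex / % |
|---|---|---|---|
| grey | 15.0 | 13.5 | 83.6 |
| grey | 25.0 | 18.0 | 77.7 |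
| grey | 40.0 | 17.7 | 76.0 |
| grey | 60.0 | 17.1 | 71.7 |
| grey | 120 | 17.5 | 70.3 |
| grey | 180 | 18.0 | 69.6 |
| ochre | 0.833 | 1.7 | 98.0 |
| ochre | 2.50 | 5.3 | 97.7 |
| ochre | 4.00 | 6.5 | 93.7 |
| ochre | 6.00 | 8.4 | 90.5 |
| ochre | 10.0 | 10.8 | 87.3 |
| ochre | 12.0 | 11.6 | 84.2 |

(each reading ± 1 percentage point)

- winter: change nothing and wait 1.5 h more
- autumn: at 5.0 h add incoming ligand, 100% of the amount charged, then wait 1.5 h
- spring: at 5.0 h add starting complex, 50.0% of the amount charged, then wait 1.5 h
- noon: at 5.0 h take out 90% of the complex with one exchanged then present, then wait 1.5 h

* complex with one exchanged, in percent of the starting complex first charged, at 5.0 h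
* what to do for the largest gain in complex with one exchanged; "none" if nothing gains more than 2 percentage points (winter / autumn / spring / noon / none)
* complex with one exchanged present, with what was taken out counted in, in percent of the starting complex first charged, after autumn
* complex with one exchanged present, with what was taken out counted in, in percent of the starting complex first charged, after noon

- what is taken out of complex with one exchanged is counted as made
- the earlier runs were read with a standard deviation of 1 percentage point
- additions bring no volume worth counting

In the first instants, complex with one exchanged reads 11.6% at 12.0 min in the ochre run, with twice the scavenger, and 13.5% at 15.0 min in the grey flask. That is much the same pace, so this reckoning takes the capture of leaving ligand as the fast step and counts each exchange as one-way. Scavenger is charged 2.00 times over the incoming ligand, which makes incoming ligand the limiting reagent.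

In the middle, from 25.0 min, complex with one exchanged stays within scatter of 18.0% while starting complex keeps falling. A selectivity factor of 3, second exchange against first, chosen to fit these readings, gives 17.9% for the 69.6% of starting complex read at 180 min, beside the reading of 18.0%.

Towards the end, the gap in the grey readings at 180 min is 12.4%. Counted as doubly exchanged, it leaves an estimated 7.20% of the budget unspent. A further exchange stays as complex with one exchanged by the net share 0.126, so this reckoning commits to 18.9% at 5.0 h. Autumn enlarges the budget, but on this curve the net share falls to nil where starting complex stands at 57.7%, and complex with one exchanged peaks there at 19.2%. With the 7.20% counted as used by 5.0 h, winter, spring and noon are expected to find little incoming ligand, so this reckoning expects no option to gain 2 percentage points.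

The forecast says 18% (range 17% to 19%), lower than this reckoning, with 18.8% after autumn, 18.9% after noon and the choice none. Its ground is that “the flat tail means ligand is practically spent”.

The flask gives 19.1%, 20.6% after autumn, 19.6% after noon and the choice none, autumn gaining 1.5 points.

    starting complex + incoming ligand ⇌ leaving ligand + complex with one exchanged (K = 4.90, k = 0.00250 L mol⁻¹ s⁻¹)
    complex with one exchanged + incoming ligand ⇌ leaving ligand + complex with two exchanged (K = 0.920, k = 0.00690 L mol⁻¹ s⁻¹)
    complex with two exchanged + incoming ligand ⇌ leaving ligand + complex with three exchanged (K = 1.50, k = 0.00580 L mol⁻¹ s⁻¹)
    leaving ligand + starting complex ⇌ idle adduct, settled at all times (K = 1.90 L mol⁻¹)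
    scavenger + leaving ligand → scavenged by-product (k = 0.250 L mol⁻¹ s⁻¹)
    incoming ligand ⇌ dormant form (K = 1.50, k = 2.60 × 10⁻⁴ s⁻¹)

With the charged concentrations, capture by scavenger taken by itself gives leaving ligand a half-life of 0.18 min, far shorter than the 37 min of starting complex by the forward first exchange. At 5.0 h the grey flask holds 19.1%, 9.46% and 3.46% of complexes with one, two and three exchanged, which is 48.4% of exchanges; dormant form and incoming ligand hold 1.60%, and together these fill the budget of 50.0%. The neighbour flask with 0.62 M of starting complex has a budget of 20.2%, its exchanges add up to 20.0%, and its complex with one exchanged stands at 12.7%.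

The readings were generated by integration for substances that don't exist; scatter was added.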